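**Retrosynthetic overview**
1. Target ⇒ epoxide-to-tetrahydrofuran ring expansion: the 9,10-cis-epoxide oxygen of an epoxy chlorohydrin displaces the C6 chloride, and stearate opens the bicyclic epoxonium ion at C10 (forms O–C6 and the ester C–O bond; the oxolane is the last ring made).
2. Epoxy chlorohydrin ⇒ hydroxyl-directed epoxidation of a (Z)-homoallylic anti-chlorohydrin (second ring: the 9,10-oxirane).
3. (Z)-Homoallylic chlorohydrin ⇒ (Z)-alkenylcopper (non-8-enylcopper + acetylene) + a terminal chloro-epoxide (first ring), itself from (R)-2-chloroheptanal (heptanal, organocatalytic chlorination) and a CH2 carbenoid.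
4. Stearic acid ⇒ C7 + C6 + C5 by two copper-catalysed Grignard couplings; 9-bromonon-1-ene ⇒ allyl Grignard + 1,6-dibromohexane.
5. Ring order: terminal oxirane (opened again) → 9,10-oxirane → oxolane by ring expansion.

Assumption: allylmagnesium bromide solution and acetylene are bought as such; the pyrrolidine catalyst in step 4 is written as (2S,5S) and is meant as the antipode that delivers the (R)-aldehyde (if the sense is the opposite, its mirror image is used).

**Step 1**
Reactants: 1 1-bromoheptane; 2 1,6-dibromohexane
Product: 4 1-bromotridecane, via heptylmagnesium bromide 3 (not isolated)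
Conditions: Mg, THF, 40 °C; then 2 (3 equiv), Li2CuCl4 (2 mol %), THF, −10 → 0 °C
Reagents that add atoms: none
Why: Kochi-type copper-catalysed sp3–sp3 Grignard coupling, kept at mono-substitution by the excess dibromide (recovered by distillation); no stereocentre.

**Step 2**
Reactants: 4 1-bromotridecane; 5 5-bromopentanoic acid
Product: 8 octadecanoic acid (stearic acid), via tridecylmagnesium bromide 6 (not isolated), via chloromagnesium 5-bromopentanoate 7 (not isolated)
Conditions: 4, Mg, THF; 5, MeMgCl (1.0 equiv), THF, −20 °C; combine, Li2CuCl4 (3 mol %), −20 → 0 °C; aq. HCl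
Reagents that add atoms: none
Why: Kochi copper-catalysed alkyl–alkyl coupling of a Grignard reagent with the magnesium salt of an ω-bromo acid, whose carboxylate is inert to RMgX at low temperature; no stereocentre.

**Step 3**
Reactants: 9 allylmagnesium bromide; 2 1,6-dibromohexane
Product: 10 9-bromonon-1-ene
Conditions: 2 (3 equiv), Li2CuCl4 (1 mol %), THF, 0 °C → rt
Reagents that add atoms: none
Why: Mono-allylation of the dibromide by Grignard SN2/Kochi coupling, the excess of 2 suppressing double substitution; no stereocentre.

**Step 4**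
Reactants: 11 heptanal
Product: 12 (2R)-2-chloroheptanal
Conditions: NCS (1.3 equiv), (2S,5S)-2,5-diphenylpyrrolidine (10 mol %), CH2Cl2, 0 °C → rt; pentane extraction, used crude at once
Reagents that add atoms: N-chlorosuccinimide, O=C1CCC(=O)N1Cl
Why: Enamine organocatalytic α-chlorination in which the C2-symmetric pyrrolidine shields one face of the E-enamine, so chlorine is delivered to the other and sets the future C6 as R (inverted to S in step 8).

**Step 5**
Reactants: 12 (2R)-2-chloroheptanal; 13 diiodomethane
Product: 16 (2S)-2-[(1R)-1-chlorohexyl]oxirane, via iodomethyllithium 14 (not isolated), via lithium (2R,3R)-3-chloro-1-iodooctan-2-olate 15 (not isolated)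
Conditions: MeLi·LiBr (1.3 equiv) added to 12 + 13, THF, −78 °C; then rt, 2 h
Reagents that add atoms: none
Why: Halomethyllithium carbonyl homologation under Cornforth control (C–Cl anti to C=O, attack past H) gives the anti iodohydrin alkoxide and sets C7 as S, and Williamson closure then occurs only on the primary C–I, leaving the secondary chloride intact.

**Step 6**
Reactants: 10 9-bromonon-1-ene; 17 acetylene; 16 (2S)-2-[(1R)-1-chlorohexyl]oxirane
Product: 21 (6R,7S,9Z)-6-chlorononadeca-9,18-dien-7-ol, via non-8-enylmagnesium bromide 18 (not isolated), via non-8-enylcopper 19 (not isolated), via (1Z)-undeca-1,10-dienylcopper 20 (not isolated)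
Conditions: 10, Mg, Et2O; CuBr·SMe2 (1 equiv), −40 °C; 17, −40 → −20 °C; then 16 (0.75 equiv), BF3·OEt2 (promoter), −78 °C; aq. NH4Cl/NH3
Reagents that add atoms: none
Why: Normant syn-carbocupration of acetylene gives the (Z)-alkenylcopper, which opens the epoxide at its terminal carbon (BF3-promoted SN2) with retention of alkene geometry, so the 9Z olefin is fixed and C6/C7 are untouched at −78 °C.

**Step 7**
Reactants: 21 (6R,7S,9Z)-6-chlorononadeca-9,18-dien-7-ol
Product: 22 (2S,3R)-3-chloro-1-[(2R,3S)-3-(non-8-en-1-yl)oxiran-2-yl]octan-2-ol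
Conditions: VO(acac)2 (5 mol %), t-BuOOH (1.5 equiv, decane), CH2Cl2, 0 °C → rt
Reagents that add atoms: tert-butyl hydroperoxide, CC(C)(C)OO
Why: Vanadium(V) hydroxyl-directed epoxidation (Sharpless–Michaelson type) touches only the homoallylic Z-olefin, and a chair vanadate transition state with the CHCl-pentyl group equatorial and an allylic H eclipsing the Z-olefin (A1,3 control) is expected to deliver oxygen syn to the 7-OH, setting C9 as R and C10 as S in a cis-epoxide.

**Step 8**
Reactants: 22 (2S,3R)-3-chloro-1-[(2R,3S)-3-(non-8-en-1-yl)oxiran-2-yl]octan-2-ol; 8 octadecanoic acid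
Product: 25 (1R)-1-[(2R,4S,5S)-4-hydroxy-5-pentyloxolan-2-yl]dec-9-en-1-yl octadecanoate (CNP0342202.1), via silver(I) octadecanoate 23 (not isolated), via 1-oxoniabicyclo[3.1.0]hexane epoxonium ion 24 (not isolated)
Conditions: 8 (2.0 equiv), Ag2O (1.0 equiv), 4 Å MS, PhMe, 60 °C, dark; then 22, AgOTf (20 mol %), 50 °C
Reagents that add atoms: none
Why: Proposed new method: Ag(I) pulls chloride from C6 while the epoxide oxygen attacks from the back through a five-membered transition state (inversion, C6 becomes S) to give epoxonium ion 24, which silver-paired stearate opens at the exocyclic C10 with inversion (C10 becomes R, C9 retained; endo attack would give a tetrahydropyran with axial groups), so the oxirane is expanded to the oxolane and the ester is placed on O10 only; the closest known reactions are silver-promoted chlorohydrin-to-tetrahydrofuran etherifications with hydroxyl nucleophiles and halonium-triggered epoxide ring expansions with carboxylate capture through the same kind of epoxonium ion.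

**Compound list**
1 | 1-bromoheptane | CCCCCCCBr | starting material
2 | 1,6-dibromohexane | BrCCCCCCBr | starting material
3 | heptylmagnesium bromide | CCCCCCC[Mg]Br | intermediate (not isolated)
4 | 1-bromotridecane | CCCCCCCCCCCCCBr | intermediate
5 | 5-bromopentanoic acid | OC(=O)CCCCBr | starting material
6 | tridecylmagnesium bromide | CCCCCCCCCCCCC[Mg]Br | intermediate (not isolated)
7 | chloromagnesium 5-bromopentanoate | [O-]C(=O)CCCCBr.[Mg+2].[Cl-] | intermediate (not isolated)
8 | octadecanoic acid (stearic acid) | CCCCCCCCCCCCCCCCCC(=O)O | intermediate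
9 | allylmagnesium bromide | C=CC[Mg]Br | starting material
10 | 9-bromonon-1-ene | BrCCCCCCCC=C | intermediate
11 | heptanal | CCCCCCC=O | starting material
12 | (2R)-2-chloroheptanal | CCCCC[C@@H](Cl)C=O | intermediate
13 | diiodomethane | ICI | starting material
14 | iodomethyllithium | [Li]CI | intermediate (not isolated)
15 | lithium (2R,3R)-3-chloro-1-iodooctan-2-olate | CCCCC[C@@H](Cl)[C@@H]([O-])CI.[Li+] | intermediate (not isolated)
16 | (2S)-2-[(1R)-1-chlorohexyl]oxirane | CCCCC[C@@H](Cl)[C@@H]1CO1 | intermediate
17 | acetylene | C#C | starting material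
18 | non-8-enylmagnesium bromide | C=CCCCCCCC[Mg]Br | intermediate (not isolated)
19 | non-8-enylcopper | C=CCCCCCCC[Cu] | intermediate (not isolated)
20 | (1Z)-undeca-1,10-dienylcopper | C=CCCCCCCC/C=C\[Cu] | intermediate (not isolated)
21 | (6R,7S,9Z)-6-chlorononadeca-9,18-dien-7-ol | CCCCC[C@@H](Cl)[C@@H](O)C/C=C\CCCCCCCC=C | intermediate
22 | (2S,3R)-3-chloro-1-[(2R,3S)-3-(non-8-en-1-yl)oxiran-2-yl]octan-2-ol, i.e. (6R,7S,9R,10S)-6-chloro-9,10-epoxynonadec-18-en-7-ol | CCCCC[C@@H](Cl)[C@@H](O)C[C@H]1O[C@H]1CCCCCCCC=C | intermediate
23 | silver(I) octadecanoate | CCCCCCCCCCCCCCCCCC(=O)[O-].[Ag+] | intermediate (not isolated)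
24 | epoxonium cation: 1-oxoniabicyclo[3.1.0]hexane with 2-pentyl (6S), 3-hydroxy (7S), ring-fusion C9 (R) and 6-(non-8-enyl) (10S) | CCCCC[C@H]1[C@@H](O)C[C@@H]2[C@H](CCCCCCCC=C)[O+]12 | intermediate (not isolated)
25 | (1R)-1-[(2R,4S,5S)-4-hydroxy-5-pentyloxolan-2-yl]dec-9-en-1-yl octadecanoate, i.e. (6S,7S,9R,10R)-6,9-epoxy-7-hydroxynonadec-18-en-10-yl stearate | C=CCCCCCCC[C@@H](OC(=O)CCCCCCCCCCCCCCCCC)[C@H]1C[C@H](O)[C@H](CCCCC)O1 | target

**Step count and risks**
Total step count: 8. Longest linear sequence: 5 steps (11 → 12 → 16 → 21 → 22 → 25).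

Three steps most likely to fail:

Step 8 (the proposed new ring expansion). The risks are endo opening of ion 24 at C9 (tetrahydropyran isomer), direct substitution at C6, and acid-induced epoxide opening. The fallback uses known chemistry and sets out from 22. The epoxide is first opened with stearic acid 8 under Ti(OiPr)4 assistance (7-OH-directed attack at the distal C10 with inversion; the C9 regioisomer is removed by chromatography) to give (6R,7S,9R,10R)-6-chloro-7,9-dihydroxynonadec-18-en-10-yl octadecanoate F1. A silver-promoted chlorohydrin etherification (AgOTf, Ag2O, THF, 50 °C) then lets the 9-OH displace the C6 chloride with inversion in a 5-exo closure. This comes back to the route at 25.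

Step 7 (sense and level of the directed epoxidation). I am not certain the vanadium epoxidation gives the syn isomer; the anti epoxide would lead to the 9,10-bis-epimer of the target. The fallback sets out from 21 and replaces reagent delivery by a tethered iodocyclisation. Boc2O/DMAP gives tert-butyl (6R,7S,9Z)-6-chlorononadeca-9,18-dien-7-yl carbonate F2. Iodine in MeCN at −20 °C (chair transition state, both groups equatorial, anti addition; reversible iodonium formation spares the terminal alkene) gives the 1,3-syn cyclic iodocarbonate (4S,6R)-4-[(1R)-1-chlorohexyl]-6-[(1R)-1-iododec-9-en-1-yl]-1,3-dioxan-2-one F3. Brief K2CO3/MeOH at −20 → 0 °C (the iodohydrin closes far faster than the chlorohydrin) comes back to the route at 22.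

Step 6 (three-stage organocopper sequence on a sensitive chloro-epoxide). The fallback sets out from 10 and 16 and makes the C8–C9 bond with an acetylide instead. Lithium acetylide–ethylenediamine in DMSO converts 10 into undec-10-en-1-yne F4. n-BuLi gives lithium undec-10-en-1-ynide F5, which opens 16 with BF3·OEt2 at −78 °C to (6R,7S)-6-chlorononadec-18-en-9-yn-7-ol F6. Semi-hydrogenation over P-2 nickel/ethylenediamine (stopped at one equivalent of H2) comes back to the route at 21.

**Further compounds**
F1 | step 8 | (6R,7S,9R,10R)-6-chloro-7,9-dihydroxynonadec-18-en-10-yl octadecanoate | CCCCC[C@@H](Cl)[C@@H](O)C[C@@H](O)[C@H](OC(=O)CCCCCCCCCCCCCCCCC)CCCCCCCC=C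
F2 | step 7 | tert-butyl (6R,7S,9Z)-6-chlorononadeca-9,18-dien-7-yl carbonate | CCCCC[C@@H](Cl)[C@@H](OC(=O)OC(C)(C)C)C/C=C\CCCCCCCC=C
F3 | step 7 | (4S,6R)-4-[(1R)-1-chlorohexyl]-6-[(1R)-1-iododec-9-en-1-yl]-1,3-dioxan-2-one | CCCCC[C@@H](Cl)[C@@H]1C[C@H]([C@H](I)CCCCCCCC=C)OC(=O)O1
F4 | step 6 | undec-10-en-1-yne | C#CCCCCCCCC=C
F5 | step 6 | lithium undec-10-en-1-ynide | [Li]C#CCCCCCCCC=C
F6 | step 6 | (6R,7S)-6-chlorononadec-18-en-9-yn-7-ol | CCCCC[C@@H](Cl)[C@@H](O)CC#CCCCCCCCC=C
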